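Everything rests on cutting the bond between the exocyclic CHBr carbon (C6, nerolidol numbering) and the fully substituted oxane carbon C7 (ring C2, bearing methyl and the ring oxygen). In one operation a carbene-catalysed decarboxylative radical acylation joins an eight-carbon bromo-oxane and a seven-carbon aldehyde, both made from (S)-linalool, as the C6 ketone. It exploits the ready formation of a tertiary α-alkoxy radical at C7 and lets the oxane ring (equatorial bromine at C10, axial methyl at C11) reset that stereocentre. The precursors are the N-acyloxyphthalimide of the oxane-2-carboxylic acid and a silyl-protected γ-hydroxy aldehyde. Reagent-controlled reduction, bromide displacement with inversion and desilylation complete the target.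

Key step: step 6

Remark: (S)-(+)-linalool is taken as commercially available in high enantiomeric purity; both fragments are drawn from it.

Step 1
Reactants: 1 (S)-(+)-linalool
Product: 2 triethyl{[(3S)-3,7-dimethylocta-1,6-dien-3-yl]oxy}silane
Conditions: TESOTf, 2,6-lutidine, CH2Cl2, −78 to 0 °C
Reagents that add atoms: triethylsilyl triflate, CC[Si](CC)(CC)OS(=O)(=O)C(F)(F)F
Why: Silyl ether protection of the hindered tertiary allylic alcohol with a silyl triflate and a hindered base masks the hydroxyl so that the later aldehyde cannot close to a lactol, and the stereocentre is untouched.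

Step 2
Reactants: 2 triethyl{[(3S)-3,7-dimethylocta-1,6-dien-3-yl]oxy}silane
Product: 4 (4S)-4-methyl-4-[(triethylsilyl)oxy]hex-5-enal, via secondary ozonide 3 (not isolated)
Conditions: O3 (1 equiv, Sudan Red 7B end point), CH2Cl2, −78 °C; then Me2S, −78 °C to rt
Reagents that add atoms: ozone, [O-][O+]=O
Why: Ozonolysis with reductive work-up (Criegee mechanism) should cleave the electron-rich trisubstituted alkene well before the monosubstituted vinyl group beside the quaternary silyloxy carbon when ozone is dosed to one equivalent, and no stereocentre is formed.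

Step 3
Reactants: 1 (S)-(+)-linalool
Product: 5 (3R,6S)-3-bromo-6-ethenyl-2,2,6-trimethyloxane (bromine trans to vinyl)
Conditions: NBS, CH2Cl2, 0 °C, dark; chromatographic separation of the C3 epimers
Reagents that add atoms: N-bromosuccinimide, O=C1CCC(=O)N1Br
Why: In this bromoetherification the tertiary hydroxyl opens the bromonium ion of the trisubstituted alkene at its more substituted carbon (Markovnikov, 6-endo closure, anti addition); the new C3 centre is not controlled because vinyl and methyl are similar in size, so the (3R,6S) isomer is separated from the (3S,6S) epimer and the linalool stereocentre serves as the resolving element for the C–Br centre.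

Step 4
Reactants: 5 (3R,6S)-3-bromo-6-ethenyl-2,2,6-trimethyloxane
Product: 7 (2S,5R)-5-bromo-2,6,6-trimethyloxane-2-carboxylic acid, via oxane-2-carbaldehyde 6 (not isolated)
Conditions: RuCl3·H2O (2 mol %), NaIO4 (5 equiv), CCl4/MeCN/H2O, rt
Reagents that add atoms: sodium periodate (oxygen donor through RuO4), [Na+].[O-]I(=O)(=O)=O; water, O
Why: RuO4-catalysed oxidative cleavage should cut the vinyl group to the carboxylic acid through the aldehyde, the ring offering no C–H bond next to oxygen for over-oxidation, and both stereocentres are untouched.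

Step 5
Reactants: 7 (2S,5R)-5-bromo-2,6,6-trimethyloxane-2-carboxylic acid
Product: 8 1,3-dioxoisoindolin-2-yl (2S,5R)-5-bromo-2,6,6-trimethyloxane-2-carboxylate
Conditions: N-hydroxyphthalimide, DIC, DMAP (cat.), CH2Cl2, rt
Reagents that add atoms: N-hydroxyphthalimide, O=C1c2ccccc2C(=O)N1O
Why: Carbodiimide (Steglich-type) esterification should give the redox-active ester that serves as the precursor of the tertiary radical.

Step 6
Reactants: 8 1,3-dioxoisoindolin-2-yl (2S,5R)-5-bromo-2,6,6-trimethyloxane-2-carboxylate; 4 (4S)-4-methyl-4-[(triethylsilyl)oxy]hex-5-enal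
Product: 9 (4S)-1-[(2S,5R)-5-bromo-2,6,6-trimethyloxan-2-yl]-4-methyl-4-[(triethylsilyl)oxy]hex-5-en-1-one
Conditions: 4 (1.5 equiv), 3-(2,6-diisopropylphenyl)-5,6,7,8-tetrahydro-4H-cyclohepta[d]thiazol-3-ium perchlorate (10 mol %), Cs2CO3 (20 mol %), DMSO, 60 °C; chromatographic removal of the minor C2 epimer
Reagents that add atoms: none
Why: In this N-heterocyclic carbene radical catalysis the carbene adds to aldehyde 4 and the deprotonated Breslow intermediate reduces ester 8 by single-electron transfer, which fragments to phthalimide anion, CO2 and the tertiary α-alkoxy radical at ring C2. That transient radical should combine with the persistent ketyl-type radical of the catalyst-bound aldehyde, and collapse of the adduct releases ketone 9 and the carbene. The closest known reaction type is the carbene-catalysed synthesis of hindered dialkyl ketones from aliphatic aldehydes and tertiary N-acyloxyphthalimides. No ring is closed. The stereocentre at ring C2 is erased in the planar radical and set again by the ring: with bromine equatorial at C5, the axial methyl at C6 lies on the same face as bromine and blocks it, so the bulky ketyl partner should bond on the opposite face and place the acyl group equatorial and trans to bromine (2S). The step needs this facial selectivity and survival of the C–Br bond; the chair with the axial C6 methyl secures the first, and the second is secured because bromine is not β to the radical centre and the base is only catalytic.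

Step 7
Reactants: 9 (4S)-1-[(2S,5R)-5-bromo-2,6,6-trimethyloxan-2-yl]-4-methyl-4-[(triethylsilyl)oxy]hex-5-en-1-one
Product: 10 (1S,4S)-1-[(2S,5R)-5-bromo-2,6,6-trimethyloxan-2-yl]-4-methyl-4-[(triethylsilyl)oxy]hex-5-en-1-ol
Conditions: (R)-2-methyl-CBS-oxazaborolidine (20 mol %), catecholborane, toluene, −78 °C
Reagents that add atoms: none
Why: In the Corey–Bakshi–Shibata reduction the (R)-oxazaborolidine should bind the ketone with the tertiary oxanyl group as the large and the CH2 chain as the small substituent and deliver hydride under reagent control to the (1S)-alcohol, while catecholborane at −78 °C leaves the vinyl group alone.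

Step 8
Reactants: 10 (1S,4S)-1-[(2S,5R)-5-bromo-2,6,6-trimethyloxan-2-yl]-4-methyl-4-[(triethylsilyl)oxy]hex-5-en-1-ol
Product: 11 {[(3S,6R)-6-bromo-6-[(2S,5R)-5-bromo-2,6,6-trimethyloxan-2-yl]-3-methylhex-1-en-3-yl]oxy}triethylsilane
Conditions: CBr4, P(n-Oct)3, 2,6-di-tert-butylpyridine, toluene, 70 °C
Reagents that add atoms: carbon tetrabromide, BrC(Br)(Br)Br
Why: In this Appel-type bromination the activated oxygen should be displaced by bromide from the rear (SN2), turning the (1S)-alcohol into the (R)-bromide with inversion, as is done for exocyclic carbinols next to a ring oxygen in bromo ether natural products.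

Step 9
Reactants: 11 {[(3S,6R)-6-bromo-6-[(2S,5R)-5-bromo-2,6,6-trimethyloxan-2-yl]-3-methylhex-1-en-3-yl]oxy}triethylsilane
Product: 12 (3S,6R)-6-bromo-6-[(2S,5R)-5-bromo-2,6,6-trimethyloxan-2-yl]-3-methylhex-1-en-3-ol
Conditions: HF·pyridine, pyridine, THF, 0 °C to rt
Reagents that add atoms: none
Why: Fluoride-mediated desilylation under buffered, non-basic conditions should free the tertiary allylic alcohol without forming an alkoxide that could displace the nearby bromide, and no stereocentre is touched.

Compound list
1 | (S)-(+)-linalool, (3S)-3,7-dimethylocta-1,6-dien-3-ol | C=C[C@@](C)(O)CCC=C(C)C | starting material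
2 | triethyl{[(3S)-3,7-dimethylocta-1,6-dien-3-yl]oxy}silane | C=C[C@@](C)(O[Si](CC)(CC)CC)CCC=C(C)C | intermediate
3 | 3,3-dimethyl-5-[(3S)-3-methyl-3-(triethylsilyloxy)pent-4-en-1-yl]-1,2,4-trioxolane (secondary ozonide, not isolated) | C=C[C@@](C)(O[Si](CC)(CC)CC)CCC1OOC(C)(C)O1 | intermediate
4 | (4S)-4-methyl-4-[(triethylsilyl)oxy]hex-5-enal | C=C[C@@](C)(O[Si](CC)(CC)CC)CCC=O | intermediate
5 | (3R,6S)-3-bromo-6-ethenyl-2,2,6-trimethyloxane | C=C[C@]1(C)CC[C@@H](Br)C(C)(C)O1 | intermediate
6 | (2S,5R)-5-bromo-2,6,6-trimethyloxane-2-carbaldehyde (not isolated) | O=C[C@]1(C)CC[C@@H](Br)C(C)(C)O1 | intermediate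
7 | (2S,5R)-5-bromo-2,6,6-trimethyloxane-2-carboxylic acid | OC(=O)[C@]1(C)CC[C@@H](Br)C(C)(C)O1 | intermediate
8 | 1,3-dioxoisoindolin-2-yl (2S,5R)-5-bromo-2,6,6-trimethyloxane-2-carboxylate | O=C(ON1C(=O)c2ccccc2C1=O)[C@]3(C)CC[C@@H](Br)C(C)(C)O3 | intermediate
9 | (4S)-1-[(2S,5R)-5-bromo-2,6,6-trimethyloxan-2-yl]-4-methyl-4-[(triethylsilyl)oxy]hex-5-en-1-one | C=C[C@@](C)(O[Si](CC)(CC)CC)CCC(=O)[C@]1(C)CC[C@@H](Br)C(C)(C)O1 | intermediate
10 | (1S,4S)-1-[(2S,5R)-5-bromo-2,6,6-trimethyloxan-2-yl]-4-methyl-4-[(triethylsilyl)oxy]hex-5-en-1-ol | C=C[C@@](C)(O[Si](CC)(CC)CC)CC[C@H](O)[C@]1(C)CC[C@@H](Br)C(C)(C)O1 | intermediate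
11 | {[(3S,6R)-6-bromo-6-[(2S,5R)-5-bromo-2,6,6-trimethyloxan-2-yl]-3-methylhex-1-en-3-yl]oxy}triethylsilane | C=C[C@@](C)(O[Si](CC)(CC)CC)CC[C@@H](Br)[C@]1(C)CC[C@@H](Br)C(C)(C)O1 | intermediate
12 | (3S,6R)-6-bromo-6-[(2S,5R)-5-bromo-2,6,6-trimethyloxan-2-yl]-3-methylhex-1-en-3-ol | C=C[C@@](C)(O)CC[C@@H](Br)[C@]1(C)CC[C@@H](Br)C(C)(C)O1 | target

Total steps: 9. Longest linear sequence: 7 steps (steps 3 to 9, from 1).

Steps most likely to fail

Step 8. The carbinol carbon is flanked by the fully substituted ring carbon, so rear-side displacement may be outrun by participation of the ring oxygen (three-membered oxonium, then bromide attack at the tertiary ring carbon with ring expansion), by participation of the silyl ether oxygen, or by elimination. The fallback sets out from 10 and returns at 11. It makes the carbon–bromine bond on an open chain where no ether oxygen can take part and rebuilds the oxane afterwards. Zn dust, NH4Cl, EtOH, reflux should open the β-bromo ether of 10 by reductive elimination to (3S,6S,7S)-3,7,11-trimethyl-3-[(triethylsilyl)oxy]dodeca-1,10-diene-6,7-diol F1. 1,1'-Sulfonyldiimidazole, NaH, THF should convert it into the cyclic sulfate (4S,5S)-4-methyl-4-(4-methylpent-3-en-1-yl)-5-[(3S)-3-methyl-3-(triethylsilyloxy)pent-4-en-1-yl]-1,3,2-dioxathiolane 2,2-dioxide F2. LiBr in THF should open this at the secondary carbon with inversion to lithium (3S,6R,7S)-6-bromo-3,7,11-trimethyl-3-[(triethylsilyl)oxy]dodeca-1,10-dien-7-yl sulfate F3. Mild hydrolysis (cat. H2SO4, H2O, THF) should then give (3S,6R,7S)-6-bromo-3,7,11-trimethyl-3-[(triethylsilyl)oxy]dodeca-1,10-dien-7-ol F4. NBS, CH2Cl2, 0 °C closes the oxane again by 6-endo bromoetherification through a chair with the bromoalkyl chain and the new bromine equatorial, which should return 11.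

Step 6. Facial selectivity may be incomplete when the ketyl partner bonds to the planar ring radical, because the ring can flip to the chair with axial bromine, which exposes the other face. The radical may also be lost by oxidation to the oxocarbenium ion, and the enolisable aldehyde may self-condense under the basic carbene conditions. The fallback sets out from 4 and 8 and returns at 9. It replaces the radical–radical coupling by a nickel-catalysed reductive acylation. NaClO2, NaH2PO4, 2-methyl-2-butene, t-BuOH/H2O should oxidise 4 to (4S)-4-methyl-4-[(triethylsilyl)oxy]hex-5-enoic acid F5. 2,2'-Dipyridyl disulfide, PPh3, CH2Cl2 should give S-(pyridin-2-yl) (4S)-4-methyl-4-[(triethylsilyl)oxy]hex-5-enethioate F6. NiBr2(dme), 4,4'-di-tert-butyl-2,2'-bipyridine, tetrakis(dimethylamino)ethylene as reductant, DMA/THF, rt then couples F6 with 8: an acyl–nickel species captures the tertiary radical, which should give 9 without base or free aldehyde. The mild organic reductant is chosen to spare the β-bromo ether.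

Step 7. Hydride delivery to the hindered ketone may be slow, reagent control may be eroded by the adjacent fully substituted stereocentre (mismatched pairing), and the vinyl group may be hydroborated. The fallback sets out from 9 and returns at 10. It is a biocatalytic reduction with an (S)-selective ketoreductase chosen from a commercial panel (NADPH recycled with glucose and glucose dehydrogenase, phosphate buffer pH 7 with i-PrOH, 30 °C), which should give 10 directly under enzyme control; no new compound is made.

Further compounds
F1 | step 8 | (3S,6S,7S)-3,7,11-trimethyl-3-[(triethylsilyl)oxy]dodeca-1,10-diene-6,7-diol | C=C[C@@](C)(O[Si](CC)(CC)CC)CC[C@H](O)[C@](O)(C)CCC=C(C)C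
F2 | step 8 | (4S,5S)-4-methyl-4-(4-methylpent-3-en-1-yl)-5-[(3S)-3-methyl-3-(triethylsilyloxy)pent-4-en-1-yl]-1,3,2-dioxathiolane 2,2-dioxide | C=C[C@@](C)(O[Si](CC)(CC)CC)CC[C@@H]1OS(=O)(=O)O[C@@]1(C)CCC=C(C)C
F3 | step 8 | lithium (3S,6R,7S)-6-bromo-3,7,11-trimethyl-3-[(triethylsilyl)oxy]dodeca-1,10-dien-7-yl sulfate | [Li+].C=C[C@@](C)(O[Si](CC)(CC)CC)CC[C@@H](Br)[C@](OS(=O)(=O)[O-])(C)CCC=C(C)C
F4 | step 8 | (3S,6R,7S)-6-bromo-3,7,11-trimethyl-3-[(triethylsilyl)oxy]dodeca-1,10-dien-7-ol | C=C[C@@](C)(O[Si](CC)(CC)CC)CC[C@@H](Br)[C@](O)(C)CCC=C(C)C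
F5 | step 6 | (4S)-4-methyl-4-[(triethylsilyl)oxy]hex-5-enoic acid | C=C[C@@](C)(O[Si](CC)(CC)CC)CCC(O)=O
F6 | step 6 | S-(pyridin-2-yl) (4S)-4-methyl-4-[(triethylsilyl)oxy]hex-5-enethioate | C=C[C@@](C)(O[Si](CC)(CC)CC)CCC(=O)Sc1ccccn1
F0 | step 7 | none | none
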